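**Retrosynthetic overview**
1. The stearate C–O bond is cut last: target 9 comes from benzylic alcohol 7 and stearoyl chloride, and 7 from methyl ester 6 by reduction.
2. The oxepine ring of 6 is opened by a retro endo-mode ring-closing enyne metathesis to enyne 5, an aryl propargyl ether with an ortho-vinyl group.
3. Enabling feature: the cross-conjugated diene of the oxepine, exocyclic C3=CH2 joined to ring C4=C5 next to the O1–C2H2 ether. O1–C2–C3–C4 is a propargyl ether (C3≡C4 a terminal alkyne), and C5 plus the exocyclic CH2 are an ortho-vinyl group.
4. Enyne 5 comes from methyl 3-formyl-4-hydroxybenzoate 1 by O-propargylation and Wittig methylenation.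
5. Ring order: the benzene ring is bought; the oxepine ring is the only ring made and is closed in step 3.

Key step: step 3

Assumption (remark on the chemistry): the target has no stereocentre, and its only geometric element, the ring alkene C4=C5, is necessarily cis in the seven-membered ring, so no enantiocontrol is needed.

**Route**

Step 1
Reactants: 1 methyl 3-formyl-4-hydroxybenzoate; 2 3-bromoprop-1-yne (propargyl bromide)
Product: 3 methyl 3-formyl-4-(prop-2-yn-1-yloxy)benzoate
Conditions: K2CO3 (1.5 equiv), propargyl bromide (1.2 equiv), DMF, rt
Reagents that add atoms: 2 propargyl bromide, C#CCBr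
Why: Williamson ether synthesis; the phenoxide, acidified by the ortho-formyl and para-ester groups, should be alkylated at oxygen by the primary propargylic bromide (SN2), with no stereocentre formed.

Step 2
Reactants: 3 methyl 3-formyl-4-(prop-2-yn-1-yloxy)benzoate; 4 methyltriphenylphosphonium bromide
Product: 5 methyl 3-ethenyl-4-(prop-2-yn-1-yloxy)benzoate
Conditions: MePPh3Br (1.2 equiv), NaHMDS (1.15 equiv), THF, 0 °C (ylide preformed); then 3, −78 → 0 °C
Reagents that add atoms: 4 methyltriphenylphosphonium bromide, C[P+](c1ccccc1)(c1ccccc1)c1ccccc1.[Br-]
Why: Wittig methylenation; the non-stabilised ylide should react with the aldehyde much faster than with the conjugated methyl ester, and a preformed ylide without excess base at low temperature should leave the propargyl ether and the terminal alkyne untouched.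

Step 3
Reactants: 5 methyl 3-ethenyl-4-(prop-2-yn-1-yloxy)benzoate
Product: 6 methyl 3-methylidene-2,3-dihydro-1-benzoxepine-7-carboxylate
Conditions: Mo(N-2,6-iPr2C6H3)(CHCMe2Ph)(2,5-Me2-pyrrolide)(OAr) monoaryloxide–pyrrolide alkylidene (OAr = hindered 2,6-diarylphenoxide, 5 mol %, made in situ from the bis-pyrrolide and ArOH), C6H6, 22 °C, 0.02 M, N2
Reagents that add atoms: none
Why: The Mo methylidene should add to the terminal alkyne with β-regiochemistry (new C–C bond to the internal alkyne carbon, Mo on the terminal carbon), and the molybdacyclobutene should open to the vinylalkylidene Mo=CH–C(=CH2)–CH2OAr, which then undergoes ring-closing metathesis with the ortho-vinyl group to form C4=C5 and return Mo=CH2. The closest known reaction type is the endo-selective ring-closing enyne metathesis of terminal 1,6- and 1,7-enynes with Mo monoaryloxide–pyrrolide alkylidenes. The seven-membered ring closes by a [2+2]/retro-[2+2] between the alkylidene carbon (the former alkyne terminus, C4) and the styrenyl CH (C5), in the endo mode, so that both alkyne carbons lie in the ring and the transferred CH2 becomes the exocyclic methylene on C3. No stereocentre is created, and the C4=C5 alkene is cis because the ring allows nothing else. The step needs endo closure (seven-membered ring) over exo closure (six-membered 3-vinyl-2H-chromene) and cyclisation over alkyne oligomerisation; the first is secured by the terminal alkyne, whose only substituent (CH2OAr) the large aryloxide pushes onto the β-carbon of the metallacycle, and by the alkyne reacting with Mo=CH2 before the less reactive styrenyl alkene, the second by the ortho-phenylene tether (two sp2 ring atoms holding the partners 1,7) and by dilution. The product's 1,1-disubstituted exocyclic alkene and conjugated cis-alkene should be inert to further metathesis.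

Step 4
Reactants: 6 methyl 3-methylidene-2,3-dihydro-1-benzoxepine-7-carboxylate
Product: 7 (3-methylidene-2,3-dihydro-1-benzoxepin-7-yl)methanol
Conditions: DIBAL-H (2.5 equiv), CH2Cl2, −78 → −20 °C; aq. Rochelle salt work-up
Reagents that add atoms: none
Why: Ester reduction with DIBAL-H; two hydride transfers should take the aryl ester to the benzylic alcohol at low temperature, where neither the conjugated diene nor the allylic aryl ether is hydroaluminated or cleaved.

Step 5
Reactants: 7 (3-methylidene-2,3-dihydro-1-benzoxepin-7-yl)methanol; 8 octadecanoyl chloride (stearoyl chloride)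
Product: 9 (3-methylidene-2,3-dihydro-1-benzoxepin-7-yl)methyl octadecanoate
Conditions: stearoyl chloride (1.1 equiv), Et3N (1.5 equiv), DMAP (0.1 equiv), CH2Cl2, 0 °C → rt
Reagents that add atoms: 8 octadecanoyl chloride, ClC(=O)CCCCCCCCCCCCCCCCC
Why: DMAP-catalysed acylation of a primary alcohol by an acid chloride (nucleophilic acyl substitution); the amine scavenges HCl, so the acid-sensitive diene and the electron-rich benzylic ester should survive.

**Compound list**
1 | methyl 3-formyl-4-hydroxybenzoate | COC(=O)c1ccc(O)c(C=O)c1 | starting material
2 | 3-bromoprop-1-yne (propargyl bromide) | C#CCBr | starting material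
3 | methyl 3-formyl-4-(prop-2-yn-1-yloxy)benzoate | COC(=O)c1ccc(OCC#C)c(C=O)c1 | intermediate
4 | methyltriphenylphosphonium bromide | C[P+](c1ccccc1)(c1ccccc1)c1ccccc1.[Br-] | starting material
5 | methyl 3-ethenyl-4-(prop-2-yn-1-yloxy)benzoate | COC(=O)c1ccc(OCC#C)c(C=C)c1 | intermediate
6 | methyl 3-methylidene-2,3-dihydro-1-benzoxepine-7-carboxylate | C=C1C=Cc2cc(C(=O)OC)ccc2OC1 | intermediate
7 | (3-methylidene-2,3-dihydro-1-benzoxepin-7-yl)methanol | C=C1C=Cc2cc(CO)ccc2OC1 | intermediate
8 | octadecanoyl chloride (stearoyl chloride) | ClC(=O)CCCCCCCCCCCCCCCCC | starting material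
9 | (3-methylidene-2,3-dihydro-1-benzoxepin-7-yl)methyl octadecanoate | C=C1C=Cc2cc(COC(=O)CCCCCCCCCCCCCCCCC)ccc2OC1 | target

**Step count**
Total steps: 5. Longest linear sequence: 5 (1 → 3 → 5 → 6 → 7 → 9).

**Steps most likely to fail, with fallbacks**

Step 3 (key step). The alkyne may insert with the opposite regiochemistry, so that the ring closes in the exo mode to a six-membered ring, or the terminal alkyne may oligomerise and consume the catalyst. The fallback builds the diene first and closes the ring by diene metathesis with ruthenium. It sets out from 3: cross enyne metathesis with ethylene (Grubbs second-generation catalyst, ethylene 1 atm, CH2Cl2, rt) should give methyl 3-formyl-4-[(2-methylidenebut-3-en-1-yl)oxy]benzoate F1, in which no tethered alkene competes. Wittig methylenation of F1 (ylide from 4 and NaHMDS, THF, −78 → 0 °C) should give methyl 3-ethenyl-4-[(2-methylidenebut-3-en-1-yl)oxy]benzoate F2. Ring-closing diene metathesis of F2 with the Grubbs first-generation catalyst (CH2Cl2, 40 °C, dilute), which spares the 1,1-disubstituted alkene, should join the two monosubstituted vinyl groups and come back to the route at 6.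

Step 2. The basic ylide may isomerise the propargyl ether to the allenyl ether or attack the ester instead of only the aldehyde. The fallback moves the olefination ahead of the ether formation. It sets out from 1: methylenation of the free phenol aldehyde with excess ylide (from 4 and KOtBu, 2.5 equiv, THF, 0 °C → rt; the first equivalent forms the phenoxide) should give methyl 3-ethenyl-4-hydroxybenzoate F3. O-Propargylation of F3 with 2 (K2CO3, acetone, 50 °C), under a base too weak to isomerise the ether, comes back to the route at 5.

Step 4. The diene may be hydroaluminated, or the electron-rich dienyl benzylic alcohol may decompose on the Lewis-acidic aluminium work-up. The fallback finishes the side chain before the diene exists and makes the ring closure the last step. It sets out from 5: DIBAL-H reduction (CH2Cl2, −78 °C) should give [3-ethenyl-4-(prop-2-yn-1-yloxy)phenyl]methanol F4. Acylation with 8 (Et3N, DMAP, CH2Cl2) should give [3-ethenyl-4-(prop-2-yn-1-yloxy)phenyl]methyl octadecanoate F5. The Mo-catalysed endo-mode enyne ring closure of F5 under the conditions of step 3, which tolerate the ester, comes back to the route at 9.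

**Further compounds**
F1 | step 3 | methyl 3-formyl-4-[(2-methylidenebut-3-en-1-yl)oxy]benzoate | COC(=O)c1ccc(OCC(=C)C=C)c(C=O)c1
F2 | step 3 | methyl 3-ethenyl-4-[(2-methylidenebut-3-en-1-yl)oxy]benzoate | COC(=O)c1ccc(OCC(=C)C=C)c(C=C)c1
F3 | step 2 | methyl 3-ethenyl-4-hydroxybenzoate | COC(=O)c1ccc(O)c(C=C)c1
F4 | step 4 | [3-ethenyl-4-(prop-2-yn-1-yloxy)phenyl]methanol | OCc1ccc(OCC#C)c(C=C)c1
F5 | step 4 | [3-ethenyl-4-(prop-2-yn-1-yloxy)phenyl]methyl octadecanoate | C=Cc1cc(COC(=O)CCCCCCCCCCCCCCCCC)ccc1OCC#C
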